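**Retrosynthetic overview**
1. Last operations: global O‑debenzylation, preceded by formation of the two aryl–C bonds at C8 and C6 of (+)‑afzelechin by 1,6‑addition to a p‑quinone methide generated from one fully built tetrahydrofuran carbinol (used twice).
2. The aroyl group at C3 comes from aryllithium opening of a fused γ‑lactone that tells the two esters of a geminal diester apart; C3 is then set by decarboxylation and equilibration.
3. Key disconnection (tetrahydrofuran ring): the C5–O1 ether bond, formed when the oxygen of 4‑(benzyloxy)benzaldehyde opens a trans donor–acceptor cyclopropane with inversion; the C2–C3 bond closes in the same operation.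
4. The cyclopropane comes from an asymmetric Michael‑initiated ring closure of a chalcone‑type enone with a bromomalonate; the enone from a Claisen–Schmidt condensation.
5. Ring order: cyclopropane → tetrahydrofuran (→ transient fused γ‑lactone, reopened) → attachment to the intact chroman of afzelechin.

Assumption: all six starting materials, including natural (2R,3S)‑(+)‑afzelechin, are bought; tetrahydrofuran positions are numbered O1, C2 (4‑oxyphenyl), C3 (acyl), C4 (side chain), C5 (2,4‑dioxyphenyl) throughout, also where the ring is named as a substituent.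

**Step 1**
Reactants: 1 2,4‑bis(benzyloxy)benzaldehyde; 2 1‑[4‑(allyloxy)phenyl]ethan‑1‑one
Product: 3 (2E)‑1‑[4‑(allyloxy)phenyl]‑3‑[2,4‑bis(benzyloxy)phenyl]prop‑2‑en‑1‑one
Conditions: KOH, EtOH, 25 °C
Reagents that add atoms: none
Why: Claisen–Schmidt aldol condensation, in which the acetophenone enolate adds to the non‑enolisable aldehyde and E1cB dehydration gives only the conjugated (E)‑enone, with aryl benzyl and allyl ethers inert to ethanolic KOH.

**Step 2**
Reactants: 4 diallyl malonate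
Product: 5 diallyl 2‑bromomalonate
Conditions: NBS (1.05 equiv), Mg(ClO4)2 (10 mol%), EtOAc, 0 → 25 °C, dark
Reagents that add atoms: N‑bromosuccinimide, O=C1CCC(=O)N1Br
Why: Lewis‑acid‑assisted electrophilic α‑bromination of a 1,3‑dicarbonyl compound, mono‑selective because the bromomalonate enolises more slowly, under ionic conditions that leave the allyl C=C bonds untouched.

**Step 3**
Reactants: 3 (2E)‑1‑[4‑(allyloxy)phenyl]‑3‑[2,4‑bis(benzyloxy)phenyl]prop‑2‑en‑1‑one; 5 diallyl 2‑bromomalonate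
Product: 6 diallyl (2R,3S)‑2‑[4‑(allyloxy)benzoyl]‑3‑[2,4‑bis(benzyloxy)phenyl]cyclopropane‑1,1‑dicarboxylate (trans)
Conditions: N‑(9‑anthracenylmethyl)quininium or ‑quinidinium bromide with free 9‑OH (10 mol%; whichever series gives (2R,3S)‑6), K2CO3 (solid), mesitylene, 0 °C; one recrystallisation
Reagents that add atoms: none
Why: Michael‑initiated ring closure under chiral ammonium phase‑transfer catalysis, in which the ion‑paired bromomalonate enolate adds to one enantioface of the enone β‑carbon and the ketone enolate then displaces bromide (3‑exo‑tet), setting the trans (2R,3S) pair that becomes C4 and C5 (the two pseudoenantiomers give opposite enantiomers of 6, so the sense is fixed by one calibration run).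

**Step 4**
Reactants: 6 diallyl (2R,3S)‑2‑[4‑(allyloxy)benzoyl]‑3‑[2,4‑bis(benzyloxy)phenyl]cyclopropane‑1,1‑dicarboxylate; 7 4‑(benzyloxy)benzaldehyde
Product: 8 diallyl (2R,4S,5R)‑4‑[4‑(allyloxy)benzoyl]‑2‑[4‑(benzyloxy)phenyl]‑5‑[2,4‑bis(benzyloxy)phenyl]tetrahydrofuran‑3,3‑dicarboxylate
Conditions: Sn(OTf)2 (10 mol%), 7 (3 equiv), CH2Cl2, −20 → 10 °C
Reagents that add atoms: none
Why: Lewis‑acid‑catalysed (3+2) annulation of a donor–acceptor cyclopropane with an aldehyde, in which the aldehyde oxygen opens the chelated malonate cyclopropane at the benzylic carbon in an SN2‑like way with inversion (this C5–O1 bond is the key bond and turns the trans cyclopropane into the 4,5‑cis ether) and the malonate enolate then closes on the oxocarbenium ion through an envelope with the new aryl group pseudo‑equatorial, setting C2 cis to C5.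

**Step 5**
Reactants: 8 diallyl (2R,4S,5R)‑4‑[4‑(allyloxy)benzoyl]‑2‑[4‑(benzyloxy)phenyl]‑5‑[2,4‑bis(benzyloxy)phenyl]tetrahydrofuran‑3,3‑dicarboxylate
Product: 10 allyl (3aS,4R,6R,6aR)‑3‑[4‑(allyloxy)phenyl]‑6‑[4‑(benzyloxy)phenyl]‑4‑[2,4‑bis(benzyloxy)phenyl]‑1‑oxohexahydrofuro[3,4‑c]furan‑6a‑carboxylate (cis‑fused γ‑lactone; C3 epimers), via hydroxy diester 9 (not isolated)
Conditions: NaBH4, THF–i‑PrOH (5:1), −20 → 0 °C; then DBU (0.2 equiv), THF, 25 °C
Reagents that add atoms: none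
Why: Chemoselective hydride reduction followed by lactonisation, in which the aryl ketone is the only group NaBH4 reduces and the resulting alkoxide attacks the allyl ester that is cis to it on the adjacent quaternary carbon (5‑exo‑trig transesterification), which differentiates the two esters; the new carbinol centre forms as a mixture and is erased in step 8.

**Step 6**
Reactants: 10 cis‑fused γ‑lactone allyl ester; 11 1‑bromo‑2,4‑bis(benzyloxy)benzene
Product: 13 allyl (2R,3S,4R,5R)‑4‑{[4‑(allyloxy)phenyl](hydroxy)methyl}‑3‑[2,4‑bis(benzyloxy)benzoyl]‑2‑[4‑(benzyloxy)phenyl]‑5‑[2,4‑bis(benzyloxy)phenyl]tetrahydrofuran‑3‑carboxylate (carbinol epimers; in equilibrium with its cyclic hemiketal), via aryllithium 12 (not isolated)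
Conditions: 11 (1.3 equiv), n‑BuLi (1.25 equiv), THF, −78 °C; then 10, −78 → −50 °C; H2O
Reagents that add atoms: none
Why: Bromine–lithium exchange and single addition of the aryllithium to the γ‑lactone, in which the strained lactone carbonyl on the convex face reacts in preference to the neopentyl‑type allyl ester and the lithium hemiketalate does not collapse at low temperature, so over‑addition is avoided and the aryl ketone sits on C3 cis to the side chain.

**Step 7**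
Reactants: 13 allyl (2R,3S,4R,5R)‑keto ester
Product: 15 {(2S,4R,5R)‑2‑[4‑(benzyloxy)phenyl]‑5‑[2,4‑bis(benzyloxy)phenyl]‑4‑[hydroxy(4‑hydroxyphenyl)methyl]tetrahydrofuran‑3‑yl}[2,4‑bis(benzyloxy)phenyl]methanone (C3 and carbinol epimers), via keto acid 14 (not isolated)
Conditions: Pd(PPh3)4 (5 mol%), morpholine (6 equiv), THF, 25 °C
Reagents that add atoms: none
Why: Tsuji–Trost deallylation with morpholine as allyl acceptor, in which zerovalent palladium ionises the allyl ester and the aryl allyl ether, the freed β‑keto acid loses CO2 through its enol at 25 °C, and C3 is left as an epimer mixture (partly held as the cyclic hemiketal with the neighbouring carbinol) that is corrected in step 8.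

**Step 8**
Reactants: 15 p‑hydroxybenzylic alcohol (2.4 equiv); 16 (+)‑afzelechin, (2R,3S)‑2‑(4‑hydroxyphenyl)chromane‑3,5,7‑triol
Product: 19 deca‑O‑benzyl ether of the target, via quinone methide 17 (not isolated), via mono‑adduct 18 (not isolated)
Conditions: TRIP (10 mol%; enantiomer that delivers the required (S)‑diarylmethine configuration), EtOAc–CH2Cl2 (1:1), 4 Å MS, 0 → 25 °C; then DBU (0.5 equiv), 25 °C
Reagents that add atoms: none
Why: Proposed new method: a chiral phosphoric acid‑catalysed, twofold diastereoselective Friedel–Crafts 1,6‑addition of unprotected (+)‑afzelechin (C8 first, then C6) to the α‑branched alkyl p‑quinone methide 17 that the acid releases from 15 by loss of water (or by opening of its hemiketal); mechanistically the acid hydrogen‑bonds the quinone methide carbonyl while its P=O oxygen holds the C7–OH or C5–OH of the phloroglucinol ring, so the ortho carbon is delivered inside the chiral pocket to the Si face of the methide carbon and rearomatisation gives the (S)‑diarylmethine under catalyst control (the acid antipode is confirmed by a test run), after which DBU equilibrates the enolisable C3, and C2 by reversible oxa‑Michael opening, to the 2,3‑trans‑3,4‑trans arrangement; closest known reaction type: chiral phosphoric acid‑catalysed asymmetric 1,6‑additions of phenols, naphthols and indoles to aryl‑substituted p‑quinone methides formed in situ from p‑hydroxybenzyl alcohols, here extended to an α‑stereogenic alkyl quinone methide and a double C‑arylation.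

**Step 9**
Reactants: 19 deca‑O‑benzyl bis‑adduct
Product: 20 target CNP0225367.3
Conditions: H2 (1 atm), Pd(OH)2/C, EtOAc–MeOH (1:1), 25 °C
Reagents that add atoms: none
Why: Hydrogenolysis of the ten aryl benzyl ethers, which cleave far faster than the dialkyl benzylic C–O bonds of the tetrahydrofuran and chroman rings or the aryl ketones under neutral conditions, so stopping at full debenzylation gives the target with all twelve stereocentres unchanged.

**Compound list**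
1 | 2,4‑bis(benzyloxy)benzaldehyde | O=Cc1ccc(OCc2ccccc2)cc1OCc1ccccc1 | starting material
2 | 1‑[4‑(allyloxy)phenyl]ethan‑1‑one | CC(=O)c1ccc(OCC=C)cc1 | starting material
3 | (2E)‑1‑[4‑(allyloxy)phenyl]‑3‑[2,4‑bis(benzyloxy)phenyl]prop‑2‑en‑1‑one | C=CCOc1ccc(cc1)C(=O)/C=C/c1ccc(OCc2ccccc2)cc1OCc1ccccc1 | intermediate
4 | diallyl malonate | C=CCOC(=O)CC(=O)OCC=C | starting material
5 | diallyl 2‑bromomalonate | C=CCOC(=O)C(Br)C(=O)OCC=C | intermediate
6 | diallyl (2R,3S)‑2‑[4‑(allyloxy)benzoyl]‑3‑[2,4‑bis(benzyloxy)phenyl]cyclopropane‑1,1‑dicarboxylate | C=CCOc1ccc(cc1)C(=O)[C@@H]2[C@@H](c1ccc(OCc3ccccc3)cc1OCc1ccccc1)C2(C(=O)OCC=C)C(=O)OCC=C | intermediate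
7 | 4‑(benzyloxy)benzaldehyde | O=Cc1ccc(OCc2ccccc2)cc1 | starting material
8 | diallyl (2R,4S,5R)‑4‑[4‑(allyloxy)benzoyl]‑2‑[4‑(benzyloxy)phenyl]‑5‑[2,4‑bis(benzyloxy)phenyl]tetrahydrofuran‑3,3‑dicarboxylate | C=CCOc1ccc(cc1)C(=O)[C@H]4C(C(=O)OCC=C)(C(=O)OCC=C)[C@@H](c1ccc(OCc2ccccc2)cc1)O[C@H]4c1ccc(OCc2ccccc2)cc1OCc1ccccc1 | intermediate
9 | diallyl (2R,4R,5R)‑4‑{[4‑(allyloxy)phenyl](hydroxy)methyl}‑2‑[4‑(benzyloxy)phenyl]‑5‑[2,4‑bis(benzyloxy)phenyl]tetrahydrofuran‑3,3‑dicarboxylate (carbinol centre unassigned) | C=CCOc1ccc(cc1)C(O)[C@H]4C(C(=O)OCC=C)(C(=O)OCC=C)[C@@H](c1ccc(OCc2ccccc2)cc1)O[C@H]4c1ccc(OCc2ccccc2)cc1OCc1ccccc1 | intermediate (not isolated)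
10 | allyl (3aS,4R,6R,6aR)‑3‑[4‑(allyloxy)phenyl]‑6‑[4‑(benzyloxy)phenyl]‑4‑[2,4‑bis(benzyloxy)phenyl]‑1‑oxohexahydrofuro[3,4‑c]furan‑6a‑carboxylate (C3 unassigned; C3a = former C4, C4 = former C5, C6 = former C2, C6a = former C3) | C=CCOc1ccc(cc1)C2OC(=O)[C@]3(C(=O)OCC=C)[C@H]2[C@H](c2ccc(OCc4ccccc4)cc2OCc2ccccc2)O[C@@H]3c1ccc(OCc2ccccc2)cc1 | intermediate
11 | 1‑bromo‑2,4‑bis(benzyloxy)benzene | Brc1ccc(OCc2ccccc2)cc1OCc1ccccc1 | starting material
12 | [2,4‑bis(benzyloxy)phenyl]lithium | [Li]c1ccc(OCc2ccccc2)cc1OCc1ccccc1 | intermediate (not isolated)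
13 | allyl (2R,3S,4R,5R)‑4‑{[4‑(allyloxy)phenyl](hydroxy)methyl}‑3‑[2,4‑bis(benzyloxy)benzoyl]‑2‑[4‑(benzyloxy)phenyl]‑5‑[2,4‑bis(benzyloxy)phenyl]tetrahydrofuran‑3‑carboxylate (carbinol centre unassigned) | C=CCOc1ccc(cc1)C(O)[C@H]4[C@](C(=O)c1ccc(OCc2ccccc2)cc1OCc1ccccc1)(C(=O)OCC=C)[C@@H](c1ccc(OCc2ccccc2)cc1)O[C@H]4c1ccc(OCc2ccccc2)cc1OCc1ccccc1 | intermediate
14 | (2R,3S,4R,5R)‑3‑[2,4‑bis(benzyloxy)benzoyl]‑2‑[4‑(benzyloxy)phenyl]‑5‑[2,4‑bis(benzyloxy)phenyl]‑4‑[hydroxy(4‑hydroxyphenyl)methyl]tetrahydrofuran‑3‑carboxylic acid (carbinol centre unassigned) | Oc1ccc(cc1)C(O)[C@H]4[C@](C(=O)c1ccc(OCc2ccccc2)cc1OCc1ccccc1)(C(=O)O)[C@@H](c1ccc(OCc2ccccc2)cc1)O[C@H]4c1ccc(OCc2ccccc2)cc1OCc1ccccc1 | intermediate (not isolated)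
15 | {(2S,4R,5R)‑2‑[4‑(benzyloxy)phenyl]‑5‑[2,4‑bis(benzyloxy)phenyl]‑4‑[hydroxy(4‑hydroxyphenyl)methyl]tetrahydrofuran‑3‑yl}[2,4‑bis(benzyloxy)phenyl]methanone (C3 and carbinol centre unassigned) | Oc1ccc(cc1)C(O)[C@H]4C(C(=O)c1ccc(OCc2ccccc2)cc1OCc1ccccc1)[C@@H](c1ccc(OCc2ccccc2)cc1)O[C@H]4c1ccc(OCc2ccccc2)cc1OCc1ccccc1 | intermediate
16 | (+)‑afzelechin, (2R,3S)‑2‑(4‑hydroxyphenyl)chromane‑3,5,7‑triol | Oc1cc(O)c2c(c1)O[C@H](c1ccc(O)cc1)[C@@H](O)C2 | starting material
17 | 4‑({(2S,4S,5R)‑3‑[2,4‑bis(benzyloxy)benzoyl]‑2‑[4‑(benzyloxy)phenyl]‑5‑[2,4‑bis(benzyloxy)phenyl]tetrahydrofuran‑4‑yl}methylidene)cyclohexa‑2,5‑dien‑1‑one (C3 unassigned) | O=C1C=CC(=C[C@H]4C(C(=O)c2ccc(OCc3ccccc3)cc2OCc2ccccc2)[C@@H](c2ccc(OCc3ccccc3)cc2)O[C@H]4c2ccc(OCc3ccccc3)cc2OCc2ccccc2)C=C1 | intermediate (not isolated)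
18 | (2R,3S)‑afzelechin carrying at C8 the (S)‑(4‑hydroxyphenyl){(2S,4S,5R)‑3‑[2,4‑bis(benzyloxy)benzoyl]‑2‑[4‑(benzyloxy)phenyl]‑5‑[2,4‑bis(benzyloxy)phenyl]tetrahydrofuran‑4‑yl}methyl group (C3 unassigned) | c1c(O)c2c(c([C@H](c3ccc(O)cc3)[C@H]4C(C(=O)c3ccc(OCc5ccccc5)cc3OCc3ccccc3)[C@@H](c3ccc(OCc5ccccc5)cc3)O[C@H]4c3ccc(OCc5ccccc5)cc3OCc3ccccc3)c1O)O[C@H](c1ccc(O)cc1)[C@@H](O)C2 | intermediate (not isolated)
19 | deca‑O‑benzyl ether of the target | O=C(c1ccc(OCc6ccccc6)cc1OCc6ccccc6)[C@H]1[C@H]([C@@H](c2ccc(O)cc2)c2c(O)c3c(c([C@H](c4ccc(O)cc4)[C@H]4[C@H](C(=O)c5ccc(OCc6ccccc6)cc5OCc6ccccc6)[C@@H](c5ccc(OCc6ccccc6)cc5)O[C@H]4c4ccc(OCc6ccccc6)cc4OCc6ccccc6)c2O)O[C@H](c2ccc(O)cc2)[C@@H](O)C3)[C@H](c2ccc(OCc6ccccc6)cc2OCc6ccccc6)O[C@@H]1c1ccc(OCc6ccccc6)cc1 | intermediate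
20 | CNP0225367.3 | O=C(c1ccc(O)cc1O)[C@H]1[C@H]([C@@H](c2ccc(O)cc2)c2c(O)c3c(c([C@H](c4ccc(O)cc4)[C@H]4[C@H](C(=O)c5ccc(O)cc5O)[C@@H](c5ccc(O)cc5)O[C@H]4c4ccc(O)cc4O)c2O)O[C@H](c2ccc(O)cc2)[C@@H](O)C3)[C@H](c2ccc(O)cc2O)O[C@@H]1c1ccc(O)cc1 | target

**Totals**
Total steps: 9. Longest linear sequence: 8 steps (steps 2–9 from 4; equally steps 1 and 3–9 from 1 and 2).

**Three steps most likely to fail**

Step 8 (the proposed new step). Risks: the C4 stereocentre may bias the methide face against the catalyst; the alkyl quinone methide may tautomerise to the vinylphenol and lose C4; the second arylation at C6 may stall; and the acid may ionise the electron‑rich C5–O bond. The fallback uses known chemistry, sets out from 15 and 16 and comes back at 20. Afzelechin is benzylated at its three phenols (BnBr, K2CO3, DMF) to (2R,3S)‑5,7‑bis(benzyloxy)‑2‑[4‑(benzyloxy)phenyl]chroman‑3‑ol F5, the standard nucleophile of interflavan couplings. F5 is then C‑alkylated at C8 and C6 with 15 under a stoichiometric Lewis acid (TMSOTf or BF3·OEt2, CH2Cl2, −78 → −20 °C), the established cationic Friedel–Crafts benzylation of 5,7‑di‑O‑benzylflavans. This gives, under substrate control, the 5,7,4'‑tri‑O‑benzyl ether of bis‑adduct 19 F6. Its methine diastereomers are separated by preparative HPLC, C3 is reset with DBU, and hydrogenolysis as in step 9 gives 20.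

Step 6. Risks: the lactone carbonyl sits on a quaternary carbon and may react slowly with the ortho‑substituted aryllithium, or the allyl ester may compete. The fallback sets out from 10 and comes back at 13. The lactone is opened with the aluminium amide made from MeNH(OMe)·HCl and AlMe3 (CH2Cl2, 0 °C) to allyl (2R,3S,4R,5R)‑4‑{[4‑(allyloxy)phenyl](hydroxy)methyl}‑2‑[4‑(benzyloxy)phenyl]‑5‑[2,4‑bis(benzyloxy)phenyl]‑3‑[methoxy(methyl)carbamoyl]tetrahydrofuran‑3‑carboxylate F4. [2,4‑Bis(benzyloxy)phenyl]magnesium bromide (from 11 and Mg, 2.5 equiv, THF, 0 °C) then converts F4 into 13 by the Weinreb ketone synthesis.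

Step 3. Risks: modest enantioselectivity or slow ring closure with the ortho‑substituted, electron‑rich β‑aryl enone. The fallback sets out from 1 and 5 and comes back at 6. Wittig homologation of 1 with Ph3P=CHCHO (toluene, 80 °C) gives (2E)‑3‑[2,4‑bis(benzyloxy)phenyl]prop‑2‑enal F1. Iminium‑catalysed Michael‑initiated ring closure with 5 (diphenylprolinol trimethylsilyl ether, antipode chosen for this sense, 2,6‑lutidine, CH2Cl2, 0 °C) gives diallyl (2S,3R)‑2‑[2,4‑bis(benzyloxy)phenyl]‑3‑formylcyclopropane‑1,1‑dicarboxylate F2. [4‑(Allyloxy)phenyl]magnesium bromide (THF, −78 °C, cold acetic acid quench) adds to the aldehyde to give diallyl (2R,3S)‑2‑{[4‑(allyloxy)phenyl](hydroxy)methyl}‑3‑[2,4‑bis(benzyloxy)phenyl]cyclopropane‑1,1‑dicarboxylate F3. Immediate Dess–Martin oxidation returns 6.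

**Further compounds**
F1 | step 3 | (2E)‑3‑[2,4‑bis(benzyloxy)phenyl]prop‑2‑enal | O=C/C=C/c1ccc(OCc2ccccc2)cc1OCc1ccccc1
F2 | step 3 | diallyl (2S,3R)‑2‑[2,4‑bis(benzyloxy)phenyl]‑3‑formylcyclopropane‑1,1‑dicarboxylate | O=C[C@@H]2[C@@H](c1ccc(OCc3ccccc3)cc1OCc1ccccc1)C2(C(=O)OCC=C)C(=O)OCC=C
F3 | step 3 | diallyl (2R,3S)‑2‑{[4‑(allyloxy)phenyl](hydroxy)methyl}‑3‑[2,4‑bis(benzyloxy)phenyl]cyclopropane‑1,1‑dicarboxylate (carbinol centre unassigned) | C=CCOc1ccc(cc1)C(O)[C@@H]2[C@@H](c1ccc(OCc3ccccc3)cc1OCc1ccccc1)C2(C(=O)OCC=C)C(=O)OCC=C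
F4 | step 6 | allyl (2R,3S,4R,5R)‑4‑{[4‑(allyloxy)phenyl](hydroxy)methyl}‑2‑[4‑(benzyloxy)phenyl]‑5‑[2,4‑bis(benzyloxy)phenyl]‑3‑[methoxy(methyl)carbamoyl]tetrahydrofuran‑3‑carboxylate (carbinol centre unassigned) | C=CCOc1ccc(cc1)C(O)[C@H]4[C@](C(=O)N(C)OC)(C(=O)OCC=C)[C@@H](c1ccc(OCc2ccccc2)cc1)O[C@H]4c1ccc(OCc2ccccc2)cc1OCc1ccccc1
F5 | step 8 | (2R,3S)‑5,7‑bis(benzyloxy)‑2‑[4‑(benzyloxy)phenyl]chroman‑3‑ol | O(Cc3ccccc3)c1cc(OCc3ccccc3)c2c(c1)O[C@H](c1ccc(OCc3ccccc3)cc1)[C@@H](O)C2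
F6 | step 8 | 5,7,4'‑tri‑O‑benzyl ether of bis‑adduct 19 | O=C(c1ccc(OCc6ccccc6)cc1OCc6ccccc6)[C@H]1[C@H]([C@@H](c2ccc(O)cc2)c2c(OCc6ccccc6)c3c(c([C@H](c4ccc(O)cc4)[C@H]4[C@H](C(=O)c5ccc(OCc6ccccc6)cc5OCc6ccccc6)[C@@H](c5ccc(OCc6ccccc6)cc5)O[C@H]4c4ccc(OCc6ccccc6)cc4OCc6ccccc6)c2OCc6ccccc6)O[C@H](c2ccc(OCc6ccccc6)cc2)[C@@H](O)C3)[C@H](c2ccc(OCc6ccccc6)cc2OCc6ccccc6)O[C@@H]1c1ccc(OCc6ccccc6)cc1
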